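**Strategy.** Numbering: C1 prenyl bridgehead, C2 to C4 dione carbons, C5 geranyl bridgehead, C7 CH-prenyl, C8 CMe2, C9 bridging carbonyl. The route rests on disconnecting C1–C9. C9 is carried as the non-enolisable carbonyl of a cyclopentanone (C5, C6, C7, C8, C9) whose C5 already bears geranyl and an (E)-3-methoxybut-2-enoyl arm (C4 to C1). One γ-deprotonation closes ring A (C1 to C5 plus C9) by vinylogous aldol addition of C1 to C9, giving the masked 2,4-dione and the C9 carbinol that drives the following oxidative shift of C8 from C9 to C1. The step exploits that C9 lies between quaternary C5 and C8 and that ring A is a 1,3,5-tricarbonyl array ending at C1.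

Key step: step 5

Remark: the target is drawn as one enol tautomer of the 3-aroyl-2,4-dione; (E)-3-methoxybut-2-enoic acid and 3-acetoxybenzoyl chloride are taken as purchasable; geranyl = (E)-3,7-dimethylocta-2,6-dien-1-yl, prenyl = 3-methylbut-2-en-1-yl.

Step 1
Reactants: 1 2-methylcyclopent-2-en-1-one; 2 4-bromo-2-methylbut-1-ene
Product: 5 (S)-2,2-dimethyl-3-(3-methylbut-3-en-1-yl)cyclopentan-1-one, via Grignard reagent 3 (not isolated), via magnesium enolate 4 (not isolated)
Conditions: 2, Mg, Et2O, rt; then 1, Cu(OTf)2 (3 mol %), chiral imidazolinium NHC precursor (4 mol %), Et2O, −30 °C; then MeI, DMPU, −30 °C → rt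
Reagents that add atoms: iodomethane, CI
Why: Copper-catalysed asymmetric conjugate addition of a Grignard reagent to an α-substituted cyclic enone with alkylative enolate trapping; the chiral carbene ligand on copper (enantiomer chosen for the S adduct) sets C7, the only stereocentre not later controlled by the substrate, and methylation of the regiodefined enolate 4 should create the gem-dimethyl C8 without touching C7.

Step 2
Reactants: 5 (S)-2,2-dimethyl-3-(3-methylbut-3-en-1-yl)cyclopentan-1-one
Product: 6 (R)-2,2-dimethyl-3-(3-methylbut-2-en-1-yl)cyclopentan-1-one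
Conditions: chloro[N,N'-bis(3,5-di-tert-butylsalicylidene)-1,1,2,2-tetramethylethane-1,2-diaminato]cobalt (3 mol %), PhSiH3 (5 mol %), benzene, rt
Reagents that add atoms: none
Why: Cobalt hydride (hydrogen-atom-transfer) alkene isomerisation should move the 1,1-disubstituted double bond one position into the more stable trisubstituted prenyl position under neutral conditions that leave the ketone and C7 untouched (the descriptor changes from S to R only through the priority rules).

Step 3
Reactants: 6 (R)-2,2-dimethyl-3-(3-methylbut-2-en-1-yl)cyclopentan-1-one; 7 (E)-3-methoxybut-2-enoic acid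
Product: 9 (4S)-2-[(E)-3-methoxybut-2-enoyl]-5,5-dimethyl-4-(3-methylbut-2-en-1-yl)cyclopentan-1-one as its C2 epimers/enol tautomers, via acid chloride 8 (not isolated)
Conditions: 7, (COCl)2, DMF (cat.), CH2Cl2, 0 °C → rt, evaporate; then 6, MgBr2·OEt2, i-Pr2NEt, CH2Cl2, rt
Reagents that add atoms: none
Why: Soft-enolisation C-acylation of a ketone with an acid chloride (magnesium enolate from MgBr2·OEt2 and amine) should give the 1,3-diketone at C5, the only enolisable position because C8 is quaternary, and installs the C4 to C1 arm with C1 cis to C4 across the enol ether double bond as ring A will require.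

Step 4
Reactants: 9 (4S)-2-[(E)-3-methoxybut-2-enoyl]-5,5-dimethyl-4-prenylcyclopentan-1-one; 10 geranyl bromide, (E)-1-bromo-3,7-dimethylocta-2,6-diene
Product: 11 (2S,4S)-2-geranyl-2-[(E)-3-methoxybut-2-enoyl]-5,5-dimethyl-4-prenylcyclopentan-1-one (geranyl trans to prenyl)
Conditions: crude 9 used at once, K2CO3, n-Bu4NI (cat.), acetone, 40 °C
Reagents that add atoms: none
Why: SN2 C-alkylation of the stabilised 2-acylcyclopentanone enolate with an allylic bromide (E geometry retained) should occur on the face of C5 anti to the C7 prenyl group, which makes C5 quaternary with geranyl trans and the acyl arm cis to that prenyl group, the relative configuration of the 7-endo target.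

Step 5
Reactants: 11 (2S,4S)-2-geranyl-2-[(E)-3-methoxybut-2-enoyl]-5,5-dimethyl-4-prenylcyclopentan-1-one
Product: 13 (2S,3aR,7aR)-3a-geranyl-7a-hydroxy-6-methoxy-1,1-dimethyl-2-prenyl-1,2,3,3a,7,7a-hexahydro-4H-inden-4-one (cis-fused), via lithium dienolate 12 (not isolated)
Conditions: LiTMP (lithium 2,2,6,6-tetramethylpiperidide, 1.2 equiv), THF, −78 → −40 °C; AcOH, −78 °C
Reagents that add atoms: none
Why: LiTMP removes a proton from the only acidic position of 11, the γ-methyl group C1 of the β-methoxy enone, to give the extended dienolate 12, whose γ-carbon adds to the C9 carbonyl and closes ring A as its lithium aldolate (intramolecular vinylogous aldol addition). The closest known reactions are γ-selective aldol additions of β-alkoxy enone and enoate dienolates and the enolate-to-cyclopentanone aldol closure that ends a diketene annulation. The six-membered ring closes in a 6-(enolendo)-exo-trig mode, and attack through the α-carbon C3 would need a four-membered ring, so γ-regioselectivity is enforced by the tether. The new C9 carbinol centre is controlled by C5, because the arm can reach only the carbonyl face on its own side and the ring fusion must be cis. Chemoselectivity rests on the substrate having no other enolisable site (C9 and C4 are flanked only by the quaternary C5 and C8 and the vinylic C3) and on an amide base without β-hydrogen that cannot reduce the hindered ketone. Retro-aldol opening should be held back by the lithium counter-ion, the low temperature and the cold acetic acid quench.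

Step 6
Reactants: 13 (2S,3aR,7aR)-3a-geranyl-7a-hydroxy-6-methoxy-1,1-dimethyl-2-prenyl-1,2,3,3a,7,7a-hexahydro-4H-inden-4-one
Product: 14 (1R,5S,7S)-5-geranyl-2-methoxy-8,8-dimethyl-7-prenylbicyclo[3.3.1]non-2-ene-4,9-dione (core numbering of the overview)
Conditions: PhI(OAc)2, KOH, MeOH, 0 °C → rt
Reagents that add atoms: none
Why: Hypervalent iodine oxidative ring expansion (semipinacol-type 1,2-shift): the dienolate of 13 should be captured by PhI(OMe)2 formed in situ, at C1 or at C3 with allylic transposition, and the C9 alkoxide then pushes the tertiary C8 from C9 to C1 with loss of PhI, which turns C9 into the bridging ketone and builds the bicyclo[3.3.1]nonane, the suprafacial shift on the cis-fused system fixing C1 relative to C5.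

Step 7
Reactants: 14 (1R,5S,7S)-5-geranyl-2-methoxy-8,8-dimethyl-7-prenylbicyclo[3.3.1]non-2-ene-4,9-dione; 15 prenyl bromide, 1-bromo-3-methylbut-2-ene
Product: 16 (1R,5S,7S)-5-geranyl-2-methoxy-8,8-dimethyl-1,7-diprenylbicyclo[3.3.1]non-2-ene-4,9-dione
Conditions: LiTMP (2.5 equiv), THF, −78 °C; 15, −78 → 0 °C; aq. NH4Cl
Reagents that add atoms: none
Why: Bridgehead lithiation and alkylation of a bicyclic vinylogous ester: C1–H is acidified by the C9 ketone and the adjacent enol ether, the pyramidal bridgehead anion keeps its configuration and should react with prenyl bromide by SN2, while any C3-lithiated material does not alkylate without copper and returns on work-up.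

Step 8
Reactants: 16 (1R,5S,7S)-5-geranyl-2-methoxy-8,8-dimethyl-1,7-diprenylbicyclo[3.3.1]non-2-ene-4,9-dione; 17 3-acetoxybenzoyl chloride
Product: 18 (1R,5R,7S)-3-(3-acetoxybenzoyl)-5-geranyl-2-methoxy-8,8-dimethyl-1,7-diprenylbicyclo[3.3.1]non-2-ene-4,9-dione (C5 descriptor changes by priority only)
Conditions: LiTMP, THF, −78 °C; then inverse addition to 17, THF, −78 °C
Reagents that add atoms: none
Why: Vinylic lithiation of the β-methoxy enone at C3, now the only acidic C–H, followed by acylation with an aroyl chloride, which should react far faster than the aryl acetate; no stereocentre is affected.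

Step 9
Reactants: 18 (1R,5R,7S)-3-(3-acetoxybenzoyl)-5-geranyl-2-methoxy-8,8-dimethyl-1,7-diprenylbicyclo[3.3.1]non-2-ene-4,9-dione
Product: 19 (1S,5S,7S)-5-geranyl-4-hydroxy-3-(3-hydroxybenzoyl)-8,8-dimethyl-1,7-diprenylbicyclo[3.3.1]non-3-ene-2,9-dione (target, CNP0236890.1)
Conditions: LiOH, dioxane/H2O, 90 °C; then 1 M HCl, 0 °C
Reagents that add atoms: lithium hydroxide, [Li+].[OH-] (oxygen at C2)
Why: Hydroxide addition–elimination at C2 of the 3-acyl vinylogous ester (vinylogous saponification) should release the enolised 2,4-dione while the same base cleaves the aryl acetate, so both masks fall in one operation and the quaternary C1 and C5 and the tertiary C7 cannot epimerise.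

**Compound list**
1 | 2-methylcyclopent-2-en-1-one | CC1=CCCC1=O | starting material
2 | 4-bromo-2-methylbut-1-ene | CC(=C)CCBr | starting material
3 | (3-methylbut-3-en-1-yl)magnesium bromide | CC(=C)CC[Mg]Br | intermediate
4 | bromomagnesium enolate of (S)-2-methyl-3-(3-methylbut-3-en-1-yl)cyclopentanone | CC1=C(O[Mg]Br)CC[C@@H]1CCC(C)=C | intermediate
5 | (S)-2,2-dimethyl-3-(3-methylbut-3-en-1-yl)cyclopentan-1-one | O=C1CC[C@H](CCC(C)=C)C1(C)C | intermediate
6 | (R)-2,2-dimethyl-3-(3-methylbut-2-en-1-yl)cyclopentan-1-one | O=C1CC[C@H](CC=C(C)C)C1(C)C | intermediate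
7 | (E)-3-methoxybut-2-enoic acid | C/C(OC)=C\C(=O)O | starting material
8 | (E)-3-methoxybut-2-enoyl chloride | C/C(OC)=C\C(Cl)=O | intermediate
9 | (4S)-2-[(E)-3-methoxybut-2-enoyl]-5,5-dimethyl-4-prenylcyclopentan-1-one (C2 epimers/enol tautomers) | O=C1C(C(=O)/C=C(/OC)C)C[C@H](CC=C(C)C)C1(C)C | intermediate
10 | geranyl bromide, (E)-1-bromo-3,7-dimethylocta-2,6-diene | CC(C)=CCC/C(C)=C/CBr | starting material
11 | (2S,4S)-2-geranyl-2-[(E)-3-methoxybut-2-enoyl]-5,5-dimethyl-4-prenylcyclopentan-1-one | O=C1[C@](C/C=C(\C)CCC=C(C)C)(C(=O)/C=C(/OC)C)C[C@H](CC=C(C)C)C1(C)C | intermediate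
12 | lithium dienolate of 11 (γ-deprotonated at C1) | [Li]OC(=CC(OC)=C)[C@]1(C/C=C(\C)CCC=C(C)C)C[C@H](CC=C(C)C)C(C)(C)C1=O | intermediate
13 | (2S,3aR,7aR)-3a-geranyl-7a-hydroxy-6-methoxy-1,1-dimethyl-2-prenyl-1,2,3,3a,7,7a-hexahydro-4H-inden-4-one | COC1=CC(=O)[C@]2(C/C=C(\C)CCC=C(C)C)C[C@H](CC=C(C)C)C(C)(C)[C@]2(O)C1 | intermediate
14 | (1R,5S,7S)-5-geranyl-2-methoxy-8,8-dimethyl-7-prenylbicyclo[3.3.1]non-2-ene-4,9-dione | CC(C)=CCC/C(C)=C/C[C@]12C[C@H](CC=C(C)C)C(C)(C)[C@H](C(OC)=CC1=O)C2=O | intermediate
15 | prenyl bromide, 1-bromo-3-methylbut-2-ene | CC(C)=CCBr | starting material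
16 | (1R,5S,7S)-5-geranyl-2-methoxy-8,8-dimethyl-1,7-diprenylbicyclo[3.3.1]non-2-ene-4,9-dione | CC(C)=CCC/C(C)=C/C[C@]12C[C@H](CC=C(C)C)C(C)(C)[C@](CC=C(C)C)(C(OC)=CC1=O)C2=O | intermediate
17 | 3-acetoxybenzoyl chloride | CC(=O)Oc1cccc(c1)C(Cl)=O | starting material
18 | (1R,5R,7S)-3-(3-acetoxybenzoyl)-5-geranyl-2-methoxy-8,8-dimethyl-1,7-diprenylbicyclo[3.3.1]non-2-ene-4,9-dione | CC(C)=CCC/C(C)=C/C[C@]12C[C@H](CC=C(C)C)C(C)(C)[C@](CC=C(C)C)(C(OC)=C(C(=O)c3cccc(OC(C)=O)c3)C1=O)C2=O | intermediate
19 | (1S,5S,7S)-5-geranyl-4-hydroxy-3-(3-hydroxybenzoyl)-8,8-dimethyl-1,7-diprenylbicyclo[3.3.1]non-3-ene-2,9-dione | CC(C)=CCC/C(C)=C/C[C@]12C[C@H](CC=C(C)C)C(C)(C)[C@](CC=C(C)C)(C(=O)C(C(=O)c3cccc(O)c3)=C1O)C2=O | target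

**Total step count:** 9. **Longest linear sequence:** 9 steps (1 → 19); compounds 2, 7, 10, 15 and 17 enter as bought.

**Steps most likely to fail**

Step 6. The iodane may be captured unproductively, or the ring-fusion bond C9–C5 or the alkoxide oxygen may compete with C8 in the 1,2-shift, because in the 7-endo series the C7 prenyl group sits under ring A and may disfavour the reactive conformer. The fallback sets out from 13. Silylation (TMSOTf, Et3N, CH2Cl2) should give the bis-trimethylsilyl diene F1, with a C9 silyl ether and a 4-silyloxy-2-methoxy-1,3-diene in ring A. NBS (THF, −78 °C) should brominate the diene terminus C1 to give the γ-bromo enone F2. AgBF4 (CH2Cl2, −20 °C) then ionises the C1–Br bond while the silyloxy-bearing C9 delivers C8 to C1 (silver-assisted semipinacol rearrangement), and the route is rejoined at 14.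

Step 7. Deprotonation may occur mainly at the vinylic C3–H, and alkylation of the hindered bridgehead anion next to C8 may be slow, so conversion stalls. The fallback sets out from 14. C3 is blocked by in situ silylation (LiTMP, Me3SiCl, THF, −78 °C) to give the 3-trimethylsilyl derivative F3. The bridgehead, now the only acidic site, is lithiated (LiTMP, −78 → 0 °C) and alkylated with 15 to give the 1-prenyl-3-trimethylsilyl compound F4. TBAF (THF) removes silicon and the route is rejoined at 16.

Step 4. Facial selectivity at C5 may be poor, since the directing C7 prenyl group is only 1,3-related to the reacting carbon, and O-alkylation may compete. The fallback sets out from 9 and replaces the substrate-controlled SN2 alkylation by a catalyst-controlled palladium asymmetric allylic alkylation (Tsuji–Trost type). Geranyl methyl carbonate is used with Pd2(dba)3 (2.5 mol %) and the enantiomer of N,N'-(cyclohexane-1,2-diyl)bis[2-(diphenylphosphanyl)benzamide] that is matched with entry anti to the prenyl group, in CH2Cl2 at rt. This should lead directly to 11 without any new compound (F0).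

Further compounds
F1 | step 6 | bis-trimethylsilyl derivative of 13 (C9 silyl ether, 4-silyloxy-2-methoxy-1,3-diene in ring A) | COC=1C=C(O[Si](C)(C)C)[C@]2(C/C=C(\C)CCC=C(C)C)C[C@H](CC=C(C)C)C(C)(C)[C@]2(O[Si](C)(C)C)C=1
F2 | step 6 | C1-bromo derivative of 13 as its C9 trimethylsilyl ether | COC1=CC(=O)[C@]2(C/C=C(\C)CCC=C(C)C)C[C@H](CC=C(C)C)C(C)(C)[C@]2(O[Si](C)(C)C)C1Br
F3 | step 7 | 3-trimethylsilyl derivative of 14 | CC(C)=CCC/C(C)=C/C[C@]12C[C@H](CC=C(C)C)C(C)(C)[C@H](C(OC)=C([Si](C)(C)C)C1=O)C2=O
F4 | step 7 | 3-trimethylsilyl derivative of 16 | CC(C)=CCC/C(C)=C/C[C@]12C[C@H](CC=C(C)C)C(C)(C)[C@](CC=C(C)C)(C(OC)=C([Si](C)(C)C)C1=O)C2=O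
F0 | step 4 | none | none
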